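**Plan**

- The target is a (3R)-3-aryl-3,5,7-trihydroxychroman-4-one. In ring C the C3 hydroxyl sits α and the C2–O1 ether bond β to the C4 ketone: the oxygen pattern of an α,β-epoxy ketone whose CH2 end has been opened by the ring A phenol oxygen. This feature allows a nucleophilic epoxidation of an α-aryl enone as key step.
- The retrosynthesis cuts O1–C2 (epoxide opening), then the two oxirane C–O bonds at C2 and C3 back to a 2-aryl enone, then C3–C4 (1-arylvinyllithium plus ring A aldehyde) and the aryl–prenyl bond of ring B.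
- Forward, ring B is prenylated by directed lithiation and turned into a trisylhydrazone (steps 1–3), ring A is capped as its triallyl ether (step 4), and the two are joined by a Shapiro coupling and oxidised to the enone (steps 5–6).
- The oxirane is formed next (step 7) and ring C last, when deallylation frees the ortho phenoxide that opens the epoxide at CH2 (step 8).
- The only stereocentre, C3 (R), is set by catalyst control at the oxirane closure in step 7 and is not touched afterwards.

Key step: step 7

Assumption: the sense of induction of a cinchona phase-transfer catalyst on this enone cannot be predicted with confidence; the pseudoenantiomer used in step 7 is chosen so that it delivers the (R)-epoxide.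

**Route**

Step 1
Reactants: 1 1-(2,4-dimethoxyphenyl)ethan-1-one (2',4'-dimethoxyacetophenone)
Product: 2 2-(2,4-dimethoxyphenyl)-2-methyl-1,3-dioxolane
Conditions: ethylene glycol (5 equiv), TsOH·H2O (5 mol%), toluene, reflux, Dean–Stark
Reagents that add atoms: ethylene glycol, OCCO
Why: Acid-catalysed ketalisation with azeotropic removal of water masks the ketone as a dioxolane that tolerates n-BuLi in the next step.

Step 2
Reactants: 2 2-(2,4-dimethoxyphenyl)-2-methyl-1,3-dioxolane; 3 1-bromo-3-methylbut-2-ene (prenyl bromide)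
Product: 6 1-[2,4-dimethoxy-3-(3-methylbut-2-en-1-yl)phenyl]ethan-1-one, via aryllithium 4 (not isolated), via prenylated dioxolane 5 (not isolated)
Conditions: n-BuLi (1.1 equiv), THF, 0 °C to rt; CuI (10 mol%), prenyl bromide (1.2 equiv), −20 °C to rt; then 1 M HCl, THF, rt
Reagents that add atoms: prenyl bromide (3), CC(C)=CCBr; water, O
Why: Directed ortho-metalation should take place at the C–H flanked by both methoxy groups, the aryllithium is alkylated at the primary carbon of prenyl bromide (copper-assisted allylic substitution), and the electron-rich aryl ketal hydrolyses in the dilute acid work-up without harm to the prenyl alkene.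

Step 3
Reactants: 6 1-[2,4-dimethoxy-3-(3-methylbut-2-en-1-yl)phenyl]ethan-1-one
Product: 7 (E)-N'-{1-[2,4-dimethoxy-3-(3-methylbut-2-en-1-yl)phenyl]ethylidene}-2,4,6-tri(propan-2-yl)benzenesulfonohydrazide
Conditions: 2,4,6-triisopropylbenzenesulfonyl hydrazide (1.05 equiv), MeOH, cat. HCl, rt
Reagents that add atoms: 2,4,6-triisopropylbenzenesulfonyl hydrazide, NNS(=O)(=O)c1c(C(C)C)cc(C(C)C)cc1C(C)C
Why: Hydrazone condensation of a methyl ketone with the trisyl hydrazide is routine and gives the arenesulfonylhydrazone needed for the Shapiro reaction, the bulky sulfonyl group suppressing ortho-lithiation of the sulfonyl arene later.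

Step 4
Reactants: 8 2,4,6-trihydroxybenzaldehyde; 9 3-bromoprop-1-ene (allyl bromide)
Product: 10 2,4,6-tris(prop-2-en-1-yloxy)benzaldehyde
Conditions: allyl bromide (3.6 equiv), K2CO3 (4 equiv), DMF, rt to 50 °C
Reagents that add atoms: allyl bromide (9), C=CCBr
Why: Williamson etherification of the three phenols in a dipolar aprotic solvent should favour O- over C-allylation because the formyl group lowers the carbon nucleophilicity of the ring.

Step 5
Reactants: 7 the trisylhydrazone; 10 2,4,6-tris(prop-2-en-1-yloxy)benzaldehyde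
Product: 12 rac-2-[2,4-dimethoxy-3-(3-methylbut-2-en-1-yl)phenyl]-1-[2,4,6-tris(prop-2-en-1-yloxy)phenyl]prop-2-en-1-ol, via vinyllithium 11 (not isolated)
Conditions: n-BuLi (2.05 equiv), THF, −78 to 0 °C (N2 evolution); −78 °C, then 10; H2O quench, base-washed silica
Reagents that add atoms: none
Why: In the Shapiro reaction double deprotonation of the hydrazone followed by loss of sulfinate and dinitrogen gives the 1-arylvinyllithium, which adds 1,2 to the aldehyde; the carbinol centre forms as a racemate and is erased in step 6.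

Step 6
Reactants: 12 the racemic allylic alcohol
Product: 13 2-[2,4-dimethoxy-3-(3-methylbut-2-en-1-yl)phenyl]-1-[2,4,6-tris(prop-2-en-1-yloxy)phenyl]prop-2-en-1-one
Conditions: activated MnO2 (15 equiv), CH2Cl2, rt; used at once in step 7
Reagents that add atoms: none
Why: MnO2 oxidation of an alcohol that is both allylic and benzylic runs under neutral conditions, which the acid-labile trialkoxybenzyl carbinol requires, and leaves the prenyl and allyl alkenes alone.

Step 7
Reactants: 13 the 2-aryl enone
Product: 15 (R)-{2-[2,4-dimethoxy-3-(3-methylbut-2-en-1-yl)phenyl]oxiran-2-yl}[2,4,6-tris(prop-2-en-1-yloxy)phenyl]methanone, via peroxy enolate 14 (not isolated)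
Conditions: cumene hydroperoxide (1.5 equiv), N-[4-(trifluoromethyl)benzyl]cinchoninium or -cinchonidinium bromide (10 mol%, pseudoenantiomer selected for the (R)-epoxide), KOH (20 mol%, 1 M aq.), toluene, −20 °C
Reagents that add atoms: cumene hydroperoxide, CC(C)(OO)c1ccccc1
Why: The cumylperoxide anion, carried into toluene as its chiral ammonium ion pair, adds to the unhindered terminal CH2 of the enone (Weitz–Scheffer conjugate addition, first C–O bond), and the α-aryl enolate 14 then attacks the proximal peroxide oxygen and expels cumyl oxide (second C–O bond). This closure of the oxirane is 3-exo-tet. The closest known reactions are the phase-transfer Weitz–Scheffer epoxidations of isoflavones and 2-alkylnaphthoquinones (α-substituted enones) and the nucleophilic epoxidation of α-substituted acroleins, where a quaternary α-centre likewise arises at ring closure. Because the conjugate addition creates no stereocentre, the configuration is decided when the enolate carbon bonds to oxygen; the selected cinchona cation, held to the enolate oxygen by ion pairing and by its free C9 hydroxyl, should shield one enolate face and deliver the (R)-epoxide under catalyst control. The step needs chemoselectivity for the enone alkene and no premature ring closure: the oxidant is a nucleophile, so the prenyl and allyl alkenes and the electron-rich arenes are left alone, and the allyl caps on both ortho oxygens of ring A rule out oxa-Michael addition.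

Step 8
Reactants: 15 the (R)-epoxy ketone
Product: 17 (3R)-3-[2,4-dimethoxy-3-(3-methylbut-2-en-1-yl)phenyl]-3,5,7-trihydroxy-2,3-dihydro-4H-chromen-4-one, via triphenol epoxy ketone 16 (not isolated)
Conditions: Pd(PPh3)4 (10 mol%), K2CO3 (4 equiv), degassed MeOH/THF, rt to 40 °C; pH 6 buffer work-up
Reagents that add atoms: none
Why: Zerovalent palladium ionises the aryl allyl ethers (Tsuji–Trost-type deallylation, the π-allyl unit passing to methanol), and the freed ortho phenoxide opens the oxirane by SN2 attack at the unsubstituted CH2 (6-endo-tet, the 5-exo alternative would need substitution at the quaternary carbon), so ring C closes with the C3 configuration carried over unchanged.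

**Compound list**

1 | 1-(2,4-dimethoxyphenyl)ethan-1-one | CC(=O)c1ccc(OC)cc1OC | starting material
2 | 2-(2,4-dimethoxyphenyl)-2-methyl-1,3-dioxolane | CC1(OCCO1)c1ccc(OC)cc1OC | intermediate
3 | 1-bromo-3-methylbut-2-ene (prenyl bromide) | CC(C)=CCBr | starting material
4 | [2,6-dimethoxy-3-(2-methyl-1,3-dioxolan-2-yl)phenyl]lithium (not isolated) | [Li]c1c(OC)ccc(C2(C)OCCO2)c1OC | intermediate
5 | 2-[2,4-dimethoxy-3-(3-methylbut-2-en-1-yl)phenyl]-2-methyl-1,3-dioxolane (not isolated) | CC(C)=CCc1c(OC)ccc(C2(C)OCCO2)c1OC | intermediate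
6 | 1-[2,4-dimethoxy-3-(3-methylbut-2-en-1-yl)phenyl]ethan-1-one | CC(=O)c1ccc(OC)c(CC=C(C)C)c1OC | intermediate
7 | (E)-N'-{1-[2,4-dimethoxy-3-(3-methylbut-2-en-1-yl)phenyl]ethylidene}-2,4,6-tri(propan-2-yl)benzenesulfonohydrazide | C/C(=N\NS(=O)(=O)c1c(C(C)C)cc(C(C)C)cc1C(C)C)c1ccc(OC)c(CC=C(C)C)c1OC | intermediate
8 | 2,4,6-trihydroxybenzaldehyde | O=Cc1c(O)cc(O)cc1O | starting material
9 | 3-bromoprop-1-ene (allyl bromide) | C=CCBr | starting material
10 | 2,4,6-tris(prop-2-en-1-yloxy)benzaldehyde | O=Cc1c(OCC=C)cc(OCC=C)cc1OCC=C | intermediate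
11 | {1-[2,4-dimethoxy-3-(3-methylbut-2-en-1-yl)phenyl]ethenyl}lithium (not isolated) | [Li]C(=C)c1ccc(OC)c(CC=C(C)C)c1OC | intermediate
12 | rac-2-[2,4-dimethoxy-3-(3-methylbut-2-en-1-yl)phenyl]-1-[2,4,6-tris(prop-2-en-1-yloxy)phenyl]prop-2-en-1-ol | C=C(C(O)c1c(OCC=C)cc(OCC=C)cc1OCC=C)c1ccc(OC)c(CC=C(C)C)c1OC | intermediate
13 | 2-[2,4-dimethoxy-3-(3-methylbut-2-en-1-yl)phenyl]-1-[2,4,6-tris(prop-2-en-1-yloxy)phenyl]prop-2-en-1-one | C=C(C(=O)c1c(OCC=C)cc(OCC=C)cc1OCC=C)c1ccc(OC)c(CC=C(C)C)c1OC | intermediate
14 | 2-[2,4-dimethoxy-3-(3-methylbut-2-en-1-yl)phenyl]-3-[(2-phenylpropan-2-yl)peroxy]-1-[2,4,6-tris(prop-2-en-1-yloxy)phenyl]prop-1-en-1-olate, ion-paired to the catalyst cation (not isolated) | [O-]C(=C(COOC(C)(C)c1ccccc1)c1ccc(OC)c(CC=C(C)C)c1OC)c1c(OCC=C)cc(OCC=C)cc1OCC=C | intermediate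
15 | (R)-{2-[2,4-dimethoxy-3-(3-methylbut-2-en-1-yl)phenyl]oxiran-2-yl}[2,4,6-tris(prop-2-en-1-yloxy)phenyl]methanone | O=C(c1c(OCC=C)cc(OCC=C)cc1OCC=C)[C@@]1(c2ccc(OC)c(CC=C(C)C)c2OC)CO1 | intermediate
16 | (R)-{2-[2,4-dimethoxy-3-(3-methylbut-2-en-1-yl)phenyl]oxiran-2-yl}(2,4,6-trihydroxyphenyl)methanone (not isolated) | O=C(c1c(O)cc(O)cc1O)[C@@]1(c2ccc(OC)c(CC=C(C)C)c2OC)CO1 | intermediate
17 | (3R)-3-[2,4-dimethoxy-3-(3-methylbut-2-en-1-yl)phenyl]-3,5,7-trihydroxy-2,3-dihydro-4H-chromen-4-one (CNP0269650.1) | COc1ccc([C@@]2(O)COc3cc(O)cc(O)c3C2=O)c(OC)c1CC=C(C)C | target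

**Step count and risks**

Total step count: 8. Longest linear sequence: 7 steps (steps 1, 2, 3, 5, 6, 7, 8 from compound 1); step 4 is the side branch.

Steps most likely to fail:

1. Step 7. The two enolate faces may be poorly distinguished at oxirane closure, because the ion pair around a twisted, doubly ortho-substituted aroyl enolate may be loose. The enone may also be lost by dimerisation before oxygen transfer.
 Fallback: this sets out from 13 and returns at 17, and places the stereocentre by reagent-controlled enolate hydroxylation instead. Deallylation of 13 with Pd(PPh3)4 and K2CO3 in MeOH frees the ortho phenoxide, which adds to the enone CH2 (oxa-Michael closure) to give rac-3-[2,4-dimethoxy-3-(3-methylbut-2-en-1-yl)phenyl]-5,7-dihydroxy-2,3-dihydro-4H-chromen-4-one F1. Silylation with TBSOTf and 2,6-lutidine should give the 5,7-bis(tert-butyldimethylsilyl) ether F2. Its sodium enolate (NaN(SiMe3)2, THF, −78 °C) is hydroxylated with the appropriate antipode of an enantiopure (8,8-dichlorocamphorsulfonyl)oxaziridine to the (3R)-3-hydroxy bis-silyl ether F3. HF·pyridine then releases 17.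

2. Step 8. While the allyl ethers ionise, the π-allyl fragment may be returned to the electron-rich carbons of ring A. Zerovalent palladium may also insert into the benzylic C–O bond of the epoxy ketone, and ionisation at the quaternary carbon would lead to five-membered closure and loss of configuration.
 Fallback: this sets out from 15 and returns at 17, and avoids π-allyl intermediates. The allyl ethers are isomerised with H2-activated [Ir(cod)(PMePh2)2]PF6 in THF to (R)-{2-[2,4-dimethoxy-3-(3-methylbut-2-en-1-yl)phenyl]oxiran-2-yl}{2,4,6-tris[(E)-prop-1-en-1-yloxy]phenyl}methanone F4. The enol ethers are then cleaved under buffered neutral conditions with HgCl2 and HgO in aqueous acetone, and NaHCO3 in MeOH brings about the phenoxide ring opening to 17.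

3. Step 5. Conversion of the hydrazone to the vinyllithium may be incomplete. The vinyllithium may also be quenched by proton transfer from the doubly activated benzylic and allylic CH2 of the prenyl group, and addition to the hindered aldehyde may be slow.
 Fallback: this sets out from 6 (with 10) and returns at 12. Ketone 6 is converted with KN(SiMe3)2 and PhNTf2 into 1-[2,4-dimethoxy-3-(3-methylbut-2-en-1-yl)phenyl]ethenyl trifluoromethanesulfonate F5. F5 is then coupled with aldehyde 10 in a Nozaki–Hiyama–Kishi reaction (CrCl2, cat. NiCl2, DMF, rt) to give 12 without a strongly basic carbanion.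

**Further compounds**

F1 | step 7 | rac-3-[2,4-dimethoxy-3-(3-methylbut-2-en-1-yl)phenyl]-5,7-dihydroxy-2,3-dihydro-4H-chromen-4-one | COc1ccc(C2COc3cc(O)cc(O)c3C2=O)c(OC)c1CC=C(C)C
F2 | step 7 | rac-5,7-bis[(tert-butyldimethylsilyl)oxy]-3-[2,4-dimethoxy-3-(3-methylbut-2-en-1-yl)phenyl]-2,3-dihydro-4H-chromen-4-one | COc1ccc(C2COc3cc(O[Si](C)(C)C(C)(C)C)cc(O[Si](C)(C)C(C)(C)C)c3C2=O)c(OC)c1CC=C(C)C
F3 | step 7 | (3R)-5,7-bis[(tert-butyldimethylsilyl)oxy]-3-[2,4-dimethoxy-3-(3-methylbut-2-en-1-yl)phenyl]-3-hydroxy-2,3-dihydro-4H-chromen-4-one | COc1ccc([C@@]2(O)COc3cc(O[Si](C)(C)C(C)(C)C)cc(O[Si](C)(C)C(C)(C)C)c3C2=O)c(OC)c1CC=C(C)C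
F4 | step 8 | (R)-{2-[2,4-dimethoxy-3-(3-methylbut-2-en-1-yl)phenyl]oxiran-2-yl}{2,4,6-tris[(E)-prop-1-en-1-yloxy]phenyl}methanone | O=C(c1c(O/C=C/C)cc(O/C=C/C)cc1O/C=C/C)[C@@]1(c2ccc(OC)c(CC=C(C)C)c2OC)CO1
F5 | step 5 | 1-[2,4-dimethoxy-3-(3-methylbut-2-en-1-yl)phenyl]ethenyl trifluoromethanesulfonate | C=C(OS(=O)(=O)C(F)(F)F)c1ccc(OC)c(CC=C(C)C)c1OC
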